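The route rests on disconnecting C6–C7, the bond shared by the ten-membered carbocycle (C1–C10) and the cis-fused α-methylene-γ-butyrolactone (O–C6–C7–C11–C12). C7 is the γ-carbon of a 2-carboxyallyl unit (C13–C11–C7) and C6 a carbinol carbon. One chromium-mediated intramolecular allylation of an acyclic aldehyde bearing a Z-2-(bromomethyl)enoate therefore closes the carbocycle, sets C6 and C7 under control of C8, unveils the exocyclic methylene and, by in situ lactonisation, forms the lactone. The precursor is a linear C6 enal/C13 bromide carrying the C3 acetate, the C8 and C9 ethers and both Z olefins, assembled from two Z-alkenyl iodides and a tartrate-derived aldehyde.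

Key step: step 24

Remark on the chemistry: germacrane numbering is used (ring carbons C1–C10, lactone carbons C11–C13, C14 on C10, C15 on C4); the SMILES is read as the 1(10)Z,4Z isomer with a cis-fused (6R,7R) lactone; TBS = tert-butyldimethylsilyl, PMB = 4-methoxybenzyl.

Steps 1–2 give alkenyl iodide 4 (C4–C6, C15), steps 3–5 aldehyde 12 (C1–C3, C10, C14), steps 6–9 join them to 18, steps 10–13 give aldehyde 24 (C7–C9 plus one carbon that is later excised), steps 14–16 give acid 28, and steps 17–27 are the main line.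

Step 1
Reactants: 1 but-2-yn-1-ol
Product: 3 (Z)-3-iodobut-2-en-1-ol, via sodium alkenylalanate 2 (not isolated)
Conditions: NaAlH2(OCH2CH2OMe)2, THF, 0 °C to rt; then I2, −78 to 0 °C
Reagents that add atoms: iodine, [I][I]
Why: Hydroxyl-directed trans-hydroalumination of the propargylic alcohol places aluminium on the methyl-bearing carbon cis to the carbinol carbon (five-membered alanate 2), and iodinolysis with retention gives the Z iodide that fixes the C4=C5 geometry.

Step 2
Reactants: 3 (Z)-3-iodobut-2-en-1-ol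
Product: 4 (Z)-tert-butyl[(3-iodobut-2-en-1-yl)oxy]dimethylsilane
Conditions: TBSCl, imidazole, CH2Cl2, 0 °C to rt
Reagents that add atoms: tert-butyldimethylsilyl chloride, CC(C)(C)[Si](C)(C)Cl
Why: Standard silylation masks the future C6 hydroxyl for the organometallic step.

Step 3
Reactants: 5 3-[(tert-butyldimethylsilyl)oxy]propanal; 6 ethyltriphenylphosphonium iodide
Product: 10 (Z)-tert-butyl[(4-iodopent-3-en-1-yl)oxy]dimethylsilane, via ethylidenetriphenylphosphorane 7 (not isolated), via (1-iodoethyl)triphenylphosphonium iodide 8 (not isolated), via (1-iodoethylidene)triphenylphosphorane 9 (not isolated)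
Conditions: 6, n-BuLi, THF, rt; I2, −78 °C; NaN(SiMe3)2, −20 °C; then 5, −78 °C
Reagents that add atoms: iodine, [I][I]
Why: Wittig olefination with the α-iodo ylide (Stork–Zhao type) passes through the kinetic cis-oxaphosphetane and should give the Z-2-iodoalkene with iodine cis to the chain, which fixes the C1=C10 geometry.

Step 4
Reactants: 10 (Z)-tert-butyl[(4-iodopent-3-en-1-yl)oxy]dimethylsilane
Product: 11 (Z)-4-iodopent-3-en-1-ol
Conditions: pyridinium p-toluenesulfonate (catalytic), MeOH, rt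
Reagents that add atoms: none
Why: Acid-catalysed methanolysis removes the primary silyl ether without touching the alkenyl iodide.

Step 5
Reactants: 11 (Z)-4-iodopent-3-en-1-ol
Product: 12 (Z)-4-iodopent-3-enal
Conditions: Dess–Martin periodinane, NaHCO3, CH2Cl2, 0 °C; used at once
Reagents that add atoms: none
Why: Buffered Dess–Martin oxidation should give the β,γ-unsaturated aldehyde without migration of the olefin into conjugation.

Step 6
Reactants: 4 (Z)-tert-butyl[(3-iodobut-2-en-1-yl)oxy]dimethylsilane; 12 (Z)-4-iodopent-3-enal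
Product: 15 racemic (2Z,6Z)-1-[(tert-butyldimethylsilyl)oxy]-7-iodo-3-methylocta-2,6-dien-4-ol, via alkenyllithium 13 (not isolated), via alkenylcerium dichloride 14 (not isolated)
Conditions: 4, t-BuLi (2 equiv), Et2O, −78 °C; CeCl3, THF, −78 °C; then 12, −78 °C
Reagents that add atoms: none
Why: Iodine–lithium exchange with retention and transmetalation to the weakly basic organocerium reagent should allow clean 1,2-addition to the enolisable aldehyde, the C3 carbinol forming as a racemate that steps 7 and 8 correct.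

Step 7
Reactants: 15 racemic (2Z,6Z)-1-[(tert-butyldimethylsilyl)oxy]-7-iodo-3-methylocta-2,6-dien-4-ol
Product: 16 (2Z,6Z)-1-[(tert-butyldimethylsilyl)oxy]-7-iodo-3-methylocta-2,6-dien-4-one
Conditions: Dess–Martin periodinane, NaHCO3, CH2Cl2, 0 °C
Reagents that add atoms: none
Why: Buffered Dess–Martin oxidation of the allylic alcohol should give the enone while both Z olefins stay in place.

Step 8
Reactants: 16 (2Z,6Z)-1-[(tert-butyldimethylsilyl)oxy]-7-iodo-3-methylocta-2,6-dien-4-one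
Product: 17 (2Z,4S,6Z)-1-[(tert-butyldimethylsilyl)oxy]-7-iodo-3-methylocta-2,6-dien-4-ol
Conditions: (R)-2-methyl-CBS-oxazaborolidine (0.2 equiv), BH3·SMe2, THF, −30 °C
Reagents that add atoms: none
Why: In this Corey–Bakshi–Shibata reduction the α-methylalkenyl group acts as the large substituent, so the (R)-oxazaborolidine should deliver hydride to the face that gives the 3S carbinol (catalyst control).

Step 9
Reactants: 17 (2Z,4S,6Z)-1-[(tert-butyldimethylsilyl)oxy]-7-iodo-3-methylocta-2,6-dien-4-ol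
Product: 18 (2Z,4S,6Z)-1-[(tert-butyldimethylsilyl)oxy]-7-iodo-3-methylocta-2,6-dien-4-yl acetate
Conditions: Ac2O, pyridine, 4-(dimethylamino)pyridine (catalytic), CH2Cl2, rt
Reagents that add atoms: acetic anhydride, CC(=O)OC(C)=O
Why: Acylation installs the C3 acetate of the target, which no later step needs to touch.

Step 10
Reactants: 19 dimethyl D-tartrate
Product: 21 dimethyl (2S,3S)-2-hydroxy-3-[(4-methoxybenzyl)oxy]butanedioate, via stannylene acetal 20 (not isolated)
Conditions: Bu2SnO, toluene, reflux with removal of water; then 4-methoxybenzyl chloride, CsF, DMF, rt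
Reagents that add atoms: 4-methoxybenzyl chloride, COc1ccc(CCl)cc1
Why: The stannylene acetal of the C2-symmetric diol is alkylated once (both hydroxyls are homotopic), which desymmetrises the tartrate without touching its stereocenters.

Step 11
Reactants: 21 dimethyl (2S,3S)-2-hydroxy-3-[(4-methoxybenzyl)oxy]butanedioate
Product: 22 (2R,3R)-3-[(4-methoxybenzyl)oxy]butane-1,2,4-triol
Conditions: LiAlH4, THF, 0 °C to rt
Reagents that add atoms: none
Why: Hydride reduction of both esters gives 2-O-PMB-D-threitol with the stereocenters intact.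

Step 12
Reactants: 22 (2R,3R)-3-[(4-methoxybenzyl)oxy]butane-1,2,4-triol
Product: 23 (2R)-2-[(4R)-2,2-dimethyl-1,3-dioxolan-4-yl]-2-[(4-methoxybenzyl)oxy]ethan-1-ol
Conditions: 2,2-dimethoxypropane, p-toluenesulfonic acid (catalytic), acetone, rt
Reagents that add atoms: 2,2-dimethoxypropane, COC(C)(C)OC
Why: Thermodynamic acetonide formation should select the terminal 1,2-diol (dioxolane over the six-membered dioxane) and leave the primary hydroxyl next to the PMB-bearing carbon free.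

Step 13
Reactants: 23 (2R)-2-[(4R)-2,2-dimethyl-1,3-dioxolan-4-yl]-2-[(4-methoxybenzyl)oxy]ethan-1-ol
Product: 24 (2S)-2-[(4R)-2,2-dimethyl-1,3-dioxolan-4-yl]-2-[(4-methoxybenzyl)oxy]acetaldehyde
Conditions: Dess–Martin periodinane, NaHCO3, CH2Cl2, 0 °C
Reagents that add atoms: none
Why: Buffered Dess–Martin oxidation should give the α-alkoxy aldehyde without epimerisation of the future C8, whose configuration comes from D-tartrate (chiral pool).

Step 14
Reactants: 25 angelic acid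
Product: 26 (Z)-2-methylbut-2-en-1-ol
Conditions: LiAlH4, Et2O, 0 °C
Reagents that add atoms: none
Why: 1,2-Hydride reduction of the acid gives the Z allylic alcohol with the olefin geometry unchanged.

Step 15
Reactants: 26 (Z)-2-methylbut-2-en-1-ol
Product: 27 [(2S,3R)-2,3-dimethyloxiran-2-yl]methanol
Conditions: Ti(OiPr)4 (catalytic), L-(+)-diethyl tartrate (catalytic), t-BuOOH, 4 Å molecular sieves, CH2Cl2, −20 °C
Reagents that add atoms: tert-butyl hydroperoxide, CC(C)(C)OO
Why: In the Sharpless asymmetric epoxidation the L-(+)-tartrate catalyst should select the olefin face that gives the 2S,3R epoxy alcohol, and the Z geometry is carried over as the cis relation of hydroxymethyl and C3 methyl.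

Step 16
Reactants: 27 [(2S,3R)-2,3-dimethyloxiran-2-yl]methanol
Product: 28 (2R,3R)-2,3-dimethyloxirane-2-carboxylic acid
Conditions: RuCl3 hydrate (catalytic), NaIO4, MeCN/EtOAc/H2O, 0 °C to rt
Reagents that add atoms: water, O
Why: Ruthenium tetroxide generated in situ oxidises the primary alcohol to the glycidic acid without opening the epoxide, the descriptor at C2 changing only by priority.

Step 17
Reactants: 18 (2Z,4S,6Z)-1-[(tert-butyldimethylsilyl)oxy]-7-iodo-3-methylocta-2,6-dien-4-yl acetate; 24 (2S)-2-[(4R)-2,2-dimethyl-1,3-dioxolan-4-yl]-2-[(4-methoxybenzyl)oxy]acetaldehyde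
Product: 30 (2Z,4S,6Z,8R,9R)-1-[(tert-butyldimethylsilyl)oxy]-9-[(4R)-2,2-dimethyl-1,3-dioxolan-4-yl]-8-hydroxy-9-[(4-methoxybenzyl)oxy]-3,7-dimethylnona-2,6-dien-4-yl acetate, via alkenylchromium dichloride 29 (not isolated)
Conditions: CrCl2 (5 equiv), NiCl2 (2 mol%), DMSO, rt
Reagents that add atoms: none
Why: In this Nozaki–Hiyama–Kishi alkenylation the nickel-catalysed formation of the alkenylchromium reagent keeps the Z geometry, and Felkin–Anh addition anti to the α-PMB ether should give the 8,9-anti alcohol (C9 R) by substrate control while acetate and silyl ether are tolerated.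

Step 18
Reactants: 30 (2Z,4S,6Z,8R,9R)-1-[(tert-butyldimethylsilyl)oxy]-9-[(4R)-2,2-dimethyl-1,3-dioxolan-4-yl]-8-hydroxy-9-[(4-methoxybenzyl)oxy]-3,7-dimethylnona-2,6-dien-4-yl acetate
Product: 31 (2Z,4S,6Z,8R,9S)-1,8-bis[(tert-butyldimethylsilyl)oxy]-9-[(4R)-2,2-dimethyl-1,3-dioxolan-4-yl]-9-[(4-methoxybenzyl)oxy]-3,7-dimethylnona-2,6-dien-4-yl acetate
Conditions: TBSOTf, 2,6-lutidine, CH2Cl2, −78 to 0 °C
Reagents that add atoms: tert-butyldimethylsilyl trifluoromethanesulfonate, CC(C)(C)[Si](C)(C)OS(=O)(=O)C(F)(F)F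
Why: The silyl triflate silylates the hindered allylic C9 hydroxyl under conditions that leave acetate and acetonide intact.

Step 19
Reactants: 31 (2Z,4S,6Z,8R,9S)-1,8-bis[(tert-butyldimethylsilyl)oxy]-9-[(4R)-2,2-dimethyl-1,3-dioxolan-4-yl]-9-[(4-methoxybenzyl)oxy]-3,7-dimethylnona-2,6-dien-4-yl acetate
Product: 33 (2R,3R,4Z,7S,8Z)-3,10-bis[(tert-butyldimethylsilyl)oxy]-2-[(4-methoxybenzyl)oxy]-4,8-dimethyl-1-oxodeca-4,8-dien-7-yl acetate, via glycol 32 (not isolated)
Conditions: H5IO6 (1.5 equiv), EtOAc, 0 °C to rt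
Reagents that add atoms: none
Why: Periodic acid hydrolyses the terminal dioxolane and cleaves the liberated glycol in one pot (Malaprade cleavage), so that the tartrate carbon C7 becomes the aldehyde while C8 keeps its configuration.

Step 20
Reactants: 33 (2R,3R,4Z,7S,8Z)-3,10-bis[(tert-butyldimethylsilyl)oxy]-2-[(4-methoxybenzyl)oxy]-4,8-dimethyl-1-oxodeca-4,8-dien-7-yl acetate; 34 methyl acrylate
Product: 35 methyl (4S,5R,6Z,9S,10Z)-9-acetoxy-5,12-bis[(tert-butyldimethylsilyl)oxy]-3-hydroxy-4-[(4-methoxybenzyl)oxy]-6,10-dimethyl-2-methylidenedodeca-6,10-dienoate (both C3 epimers)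
Conditions: 34 (excess), 1,4-diazabicyclo[2.2.2]octane (1 equiv), DMSO, rt
Reagents that add atoms: none
Why: In this Morita–Baylis–Hillman reaction the α-alkoxy aldehyde is an activated acceptor for the amine–acrylate zwitterion, and the configuration of the new C7 carbinol is of no consequence because step 21 removes it.

Step 21
Reactants: 35 methyl (4S,5R,6Z,9S,10Z)-9-acetoxy-5,12-bis[(tert-butyldimethylsilyl)oxy]-3-hydroxy-4-[(4-methoxybenzyl)oxy]-6,10-dimethyl-2-methylidenedodeca-6,10-dienoate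
Product: 36 methyl (2Z,4S,5R,6Z,9S,10Z)-9-acetoxy-2-(bromomethyl)-5,12-bis[(tert-butyldimethylsilyl)oxy]-4-[(4-methoxybenzyl)oxy]-6,10-dimethyldodeca-2,6,10-trienoate
Conditions: N-bromosuccinimide, Me2S, CH2Cl2, 0 °C to rt
Reagents that add atoms: N-bromosuccinimide, O=C1CCC(=O)N1Br
Why: Corey–Kim type activation of the allylic alcohol and SN2′ attack of bromide should give, from both C7 epimers, the thermodynamically preferred Z-2-(bromomethyl)enoate with C8 cis to CH2Br.

Step 22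
Reactants: 36 methyl (2Z,4S,5R,6Z,9S,10Z)-9-acetoxy-2-(bromomethyl)-5,12-bis[(tert-butyldimethylsilyl)oxy]-4-[(4-methoxybenzyl)oxy]-6,10-dimethyldodeca-2,6,10-trienoate
Product: 37 methyl (2Z,4S,5R,6Z,9S,10Z)-9-acetoxy-2-(bromomethyl)-5-[(tert-butyldimethylsilyl)oxy]-12-hydroxy-4-[(4-methoxybenzyl)oxy]-6,10-dimethyldodeca-2,6,10-trienoate
Conditions: aqueous HF, MeCN, 0 °C
Reagents that add atoms: none
Why: The primary allylic silyl ether at C6 should cleave much faster than the hindered secondary one at C9, and the amine-free medium spares the allylic bromide (chemoselective desilylation).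

Step 23
Reactants: 37 methyl (2Z,4S,5R,6Z,9S,10Z)-9-acetoxy-2-(bromomethyl)-5-[(tert-butyldimethylsilyl)oxy]-12-hydroxy-4-[(4-methoxybenzyl)oxy]-6,10-dimethyldodeca-2,6,10-trienoate
Product: 38 methyl (2Z,4S,5R,6Z,9S,10Z)-9-acetoxy-2-(bromomethyl)-5-[(tert-butyldimethylsilyl)oxy]-4-[(4-methoxybenzyl)oxy]-6,10-dimethyl-12-oxododeca-2,6,10-trienoate
Conditions: Dess–Martin periodinane, NaHCO3, CH2Cl2, 0 °C
Reagents that add atoms: none
Why: Buffered Dess–Martin oxidation should give the Z enal without isomerisation and without touching the allylic bromide.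

Step 24
Reactants: 38 methyl (2Z,4S,5R,6Z,9S,10Z)-9-acetoxy-2-(bromomethyl)-5-[(tert-butyldimethylsilyl)oxy]-4-[(4-methoxybenzyl)oxy]-6,10-dimethyl-12-oxododeca-2,6,10-trienoate
Product: 41 (3S,6R,7R,8S,9R)-3-acetoxy-9-[(tert-butyldimethylsilyl)oxy]-8-[(4-methoxybenzyl)oxy]germacra-1(10)Z,4Z,11(13)-trien-12,6-olide, via allylchromium dichloride 39 (not isolated), via chromium alkoxide 40 (not isolated)
Conditions: CrCl2 (10 equiv), THF/DMF (4:1), rt, 38 added by syringe pump to a final 0.002 M; aqueous NH4Cl work-up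
Reagents that add atoms: none
Why: Two equivalents of CrCl2 reduce the allylic bromide to the (2-methoxycarbonyl)allylchromium species 39 (trivalent chromium), whose γ-carbon C7 adds to the tethered C6 aldehyde through a chair Zimmerman–Traxler transition state, and the chromium alkoxide 40 then acylates on the C12 ester to give the lactone. The closest known reactions are the chromium-mediated Barbier (Nozaki–Hiyama–Kishi) macrocyclisations of 2-(bromomethyl)enoate aldehydes to germacranolides and the intermolecular coupling of Z-2-(bromomethyl)alk-2-enoates with aldehydes to cis-β,γ-disubstituted α-methylene-γ-butyrolactones. The ten-membered carbocycle closes by carbonyl addition at C6 (10-exo-trig, SE2′ at the allyl unit) and the γ-lactone by 5-exo-trig acyl substitution at C12. C6 and C7 are new: their cis relation should follow from the Z allyl geometry with C5 equatorial in the chair, and the face of C7 is controlled by C8, whose ether oxygen can chelate chromium in a six-membered ring through the Z olefin so that the aldehyde, tethered through C9, adds anti to C9 (6R,7R). The step needs ring closure to beat intermolecular coupling, which slow addition at high dilution and the two chain-folding Z olefins should secure, and γ- over α-attack, which is inherent to allylchromium reagents.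

Step 25
Reactants: 41 (3S,6R,7R,8S,9R)-3-acetoxy-9-[(tert-butyldimethylsilyl)oxy]-8-[(4-methoxybenzyl)oxy]germacra-1(10)Z,4Z,11(13)-trien-12,6-olide
Product: 42 (3S,6R,7S,8S,9R)-3-acetoxy-9-[(tert-butyldimethylsilyl)oxy]-8-hydroxygermacra-1(10)Z,4Z,11(13)-trien-12,6-olide
Conditions: DDQ, CH2Cl2/pH 7 buffer, 0 °C
Reagents that add atoms: none
Why: Oxidative cleavage of the PMB ether by DDQ frees only the C8 hydroxyl, the C7 descriptor changing by priority and not in space.

Step 26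
Reactants: 42 (3S,6R,7S,8S,9R)-3-acetoxy-9-[(tert-butyldimethylsilyl)oxy]-8-hydroxygermacra-1(10)Z,4Z,11(13)-trien-12,6-olide; 28 (2R,3R)-2,3-dimethyloxirane-2-carboxylic acid
Product: 44 (3S,6R,7R,8S,9R)-3-acetoxy-9-[(tert-butyldimethylsilyl)oxy]-8-{[(2R,3R)-2,3-dimethyloxirane-2-carbonyl]oxy}germacra-1(10)Z,4Z,11(13)-trien-12,6-olide, via mixed anhydride 43 (not isolated)
Conditions: 28, 2,4,6-trichlorobenzoyl chloride, Et3N, toluene, rt; then 42, 4-(dimethylamino)pyridine, toluene, 40 °C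
Reagents that add atoms: none
Why: Yamaguchi esterification through mixed anhydride 43 should acylate the hindered C8 hydroxyl with the preformed epoxy acid, whose stereocenters are not involved.

Step 27
Reactants: 44 (3S,6R,7R,8S,9R)-3-acetoxy-9-[(tert-butyldimethylsilyl)oxy]-8-{[(2R,3R)-2,3-dimethyloxirane-2-carbonyl]oxy}germacra-1(10)Z,4Z,11(13)-trien-12,6-olide
Product: 45 (3S,6R,7R,8S,9R)-3-acetoxy-9-hydroxy-8-{[(2R,3R)-2,3-dimethyloxirane-2-carbonyl]oxy}germacra-1(10)Z,4Z,11(13)-trien-12,6-olide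
Conditions: HF·pyridine, THF, 0 °C to rt
Reagents that add atoms: none
Why: Desilylation with buffered fluoride should free the C9 hydroxyl without acyl migration, epoxide opening or addition to the α-methylene lactone.

Compound list

1 | but-2-yn-1-ol | CC#CCO | starting material
2 | sodium alkenylalanate (cyclic 1,2-oxaluminole ate complex, aluminium on the methyl-bearing carbon cis to CH2O) | [Na+].CC1=CCO[Al-]1(OCCOC)OCCOC | intermediate
3 | (Z)-3-iodobut-2-en-1-ol | OC/C=C(/C)I | intermediate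
4 | (Z)-tert-butyl[(3-iodobut-2-en-1-yl)oxy]dimethylsilane | CC(C)(C)[Si](C)(C)OC/C=C(/C)I | intermediate
5 | 3-[(tert-butyldimethylsilyl)oxy]propanal | CC(C)(C)[Si](C)(C)OCCC=O | starting material
6 | ethyltriphenylphosphonium iodide | CC[P+](c1ccccc1)(c1ccccc1)c1ccccc1.[I-] | starting material
7 | ethylidenetriphenylphosphorane | CC=P(c1ccccc1)(c1ccccc1)c1ccccc1 | intermediate
8 | (1-iodoethyl)triphenylphosphonium iodide | CC(I)[P+](c1ccccc1)(c1ccccc1)c1ccccc1.[I-] | intermediate
9 | (1-iodoethylidene)triphenylphosphorane | CC(I)=P(c1ccccc1)(c1ccccc1)c1ccccc1 | intermediate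
10 | (Z)-tert-butyl[(4-iodopent-3-en-1-yl)oxy]dimethylsilane | CC(C)(C)[Si](C)(C)OCC/C=C(/C)I | intermediate
11 | (Z)-4-iodopent-3-en-1-ol | OCC/C=C(/C)I | intermediate
12 | (Z)-4-iodopent-3-enal | O=CC/C=C(/C)I | intermediate
13 | alkenyllithium from 4 (lithium cis to the CH2OTBS group) | CC(C)(C)[Si](C)(C)OC/C=C(/C)[Li] | intermediate
14 | alkenylcerium dichloride from 13 (cerium cis to the CH2OTBS group) | CC(C)(C)[Si](C)(C)OC/C=C(/C)[Ce](Cl)Cl | intermediate
15 | racemic (2Z,6Z)-1-[(tert-butyldimethylsilyl)oxy]-7-iodo-3-methylocta-2,6-dien-4-ol | CC(C)(C)[Si](C)(C)OC/C=C(/C)C(O)C/C=C(/C)I | intermediate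
16 | (2Z,6Z)-1-[(tert-butyldimethylsilyl)oxy]-7-iodo-3-methylocta-2,6-dien-4-one | CC(C)(C)[Si](C)(C)OC/C=C(/C)C(=O)C/C=C(/C)I | intermediate
17 | (2Z,4S,6Z)-1-[(tert-butyldimethylsilyl)oxy]-7-iodo-3-methylocta-2,6-dien-4-ol | CC(C)(C)[Si](C)(C)OC/C=C(/C)[C@@H](O)C/C=C(/C)I | intermediate
18 | (2Z,4S,6Z)-1-[(tert-butyldimethylsilyl)oxy]-7-iodo-3-methylocta-2,6-dien-4-yl acetate | CC(C)(C)[Si](C)(C)OC/C=C(/C)[C@@H](OC(C)=O)C/C=C(/C)I | intermediate
19 | dimethyl D-tartrate, dimethyl (2S,3S)-2,3-dihydroxybutanedioate | COC(=O)[C@@H](O)[C@H](O)C(=O)OC | starting material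
20 | stannylene acetal, dimethyl (4S,5S)-2,2-dibutyl-1,3,2-dioxastannolane-4,5-dicarboxylate | COC(=O)[C@H]1O[Sn](CCCC)(CCCC)O[C@@H]1C(=O)OC | intermediate
21 | dimethyl (2S,3S)-2-hydroxy-3-[(4-methoxybenzyl)oxy]butanedioate | COC(=O)[C@@H](OCc1ccc(OC)cc1)[C@H](O)C(=O)OC | intermediate
22 | (2R,3R)-3-[(4-methoxybenzyl)oxy]butane-1,2,4-triol (2-O-PMB-D-threitol) | OC[C@@H](OCc1ccc(OC)cc1)[C@H](O)CO | intermediate
23 | (2R)-2-[(4R)-2,2-dimethyl-1,3-dioxolan-4-yl]-2-[(4-methoxybenzyl)oxy]ethan-1-ol | OC[C@@H](OCc1ccc(OC)cc1)[C@H]1COC(C)(C)O1 | intermediate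
24 | (2S)-2-[(4R)-2,2-dimethyl-1,3-dioxolan-4-yl]-2-[(4-methoxybenzyl)oxy]acetaldehyde (2-O-PMB-3,4-O-isopropylidene-D-threose) | O=C[C@@H](OCc1ccc(OC)cc1)[C@H]1COC(C)(C)O1 | intermediate
25 | angelic acid, (Z)-2-methylbut-2-enoic acid | C/C=C(/C)C(=O)O | starting material
26 | (Z)-2-methylbut-2-en-1-ol | C/C=C(/C)CO | intermediate
27 | [(2S,3R)-2,3-dimethyloxiran-2-yl]methanol | OC[C@]1(C)O[C@@H]1C | intermediate
28 | (2R,3R)-2,3-dimethyloxirane-2-carboxylic acid | OC(=O)[C@]1(C)O[C@@H]1C | intermediate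
29 | alkenylchromium dichloride from 18 (chromium in place of iodine, same olefin geometry) | CC(C)(C)[Si](C)(C)OC/C=C(/C)[C@@H](OC(C)=O)C/C=C(/C)[Cr](Cl)Cl | intermediate
30 | (2Z,4S,6Z,8R,9R)-1-[(tert-butyldimethylsilyl)oxy]-9-[(4R)-2,2-dimethyl-1,3-dioxolan-4-yl]-8-hydroxy-9-[(4-methoxybenzyl)oxy]-3,7-dimethylnona-2,6-dien-4-yl acetate | CC(C)(C)[Si](C)(C)OC/C=C(/C)[C@@H](OC(C)=O)C/C=C(/C)[C@@H](O)[C@@H](OCc1ccc(OC)cc1)[C@H]1COC(C)(C)O1 | intermediate
31 | (2Z,4S,6Z,8R,9S)-1,8-bis[(tert-butyldimethylsilyl)oxy]-9-[(4R)-2,2-dimethyl-1,3-dioxolan-4-yl]-9-[(4-methoxybenzyl)oxy]-3,7-dimethylnona-2,6-dien-4-yl acetate | CC(C)(C)[Si](C)(C)OC/C=C(/C)[C@@H](OC(C)=O)C/C=C(/C)[C@@H](O[Si](C)(C)C(C)(C)C)[C@@H](OCc1ccc(OC)cc1)[C@H]1COC(C)(C)O1 | intermediate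
32 | glycol, (2Z,4S,6Z,8R,9S,10R)-1,8-bis[(tert-butyldimethylsilyl)oxy]-10,11-dihydroxy-9-[(4-methoxybenzyl)oxy]-3,7-dimethylundeca-2,6-dien-4-yl acetate | CC(C)(C)[Si](C)(C)OC/C=C(/C)[C@@H](OC(C)=O)C/C=C(/C)[C@@H](O[Si](C)(C)C(C)(C)C)[C@@H](OCc1ccc(OC)cc1)[C@H](O)CO | intermediate
33 | (2R,3R,4Z,7S,8Z)-3,10-bis[(tert-butyldimethylsilyl)oxy]-2-[(4-methoxybenzyl)oxy]-4,8-dimethyl-1-oxodeca-4,8-dien-7-yl acetate | CC(C)(C)[Si](C)(C)OC/C=C(/C)[C@@H](OC(C)=O)C/C=C(/C)[C@@H](O[Si](C)(C)C(C)(C)C)[C@@H](OCc1ccc(OC)cc1)C=O | intermediate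
34 | methyl acrylate | C=CC(=O)OC | starting material
35 | methyl (4S,5R,6Z,9S,10Z)-9-acetoxy-5,12-bis[(tert-butyldimethylsilyl)oxy]-3-hydroxy-4-[(4-methoxybenzyl)oxy]-6,10-dimethyl-2-methylidenedodeca-6,10-dienoate (both C3 epimers) | CC(C)(C)[Si](C)(C)OC/C=C(/C)[C@@H](OC(C)=O)C/C=C(/C)[C@@H](O[Si](C)(C)C(C)(C)C)[C@@H](OCc1ccc(OC)cc1)C(O)C(=C)C(=O)OC | intermediate
36 | methyl (2Z,4S,5R,6Z,9S,10Z)-9-acetoxy-2-(bromomethyl)-5,12-bis[(tert-butyldimethylsilyl)oxy]-4-[(4-methoxybenzyl)oxy]-6,10-dimethyldodeca-2,6,10-trienoate | CC(C)(C)[Si](C)(C)OC/C=C(/C)[C@@H](OC(C)=O)C/C=C(/C)[C@@H](O[Si](C)(C)C(C)(C)C)[C@@H](OCc1ccc(OC)cc1)/C=C(\CBr)C(=O)OC | intermediate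
37 | methyl (2Z,4S,5R,6Z,9S,10Z)-9-acetoxy-2-(bromomethyl)-5-[(tert-butyldimethylsilyl)oxy]-12-hydroxy-4-[(4-methoxybenzyl)oxy]-6,10-dimethyldodeca-2,6,10-trienoate | OC/C=C(/C)[C@@H](OC(C)=O)C/C=C(/C)[C@@H](O[Si](C)(C)C(C)(C)C)[C@@H](OCc1ccc(OC)cc1)/C=C(\CBr)C(=O)OC | intermediate
38 | methyl (2Z,4S,5R,6Z,9S,10Z)-9-acetoxy-2-(bromomethyl)-5-[(tert-butyldimethylsilyl)oxy]-4-[(4-methoxybenzyl)oxy]-6,10-dimethyl-12-oxododeca-2,6,10-trienoate | O=C/C=C(/C)[C@@H](OC(C)=O)C/C=C(/C)[C@@H](O[Si](C)(C)C(C)(C)C)[C@@H](OCc1ccc(OC)cc1)/C=C(\CBr)C(=O)OC | intermediate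
39 | allylchromium dichloride from 38 (CrCl2 in place of bromine on C13) | O=C/C=C(/C)[C@@H](OC(C)=O)C/C=C(/C)[C@@H](O[Si](C)(C)C(C)(C)C)[C@@H](OCc1ccc(OC)cc1)/C=C(\C[Cr](Cl)Cl)C(=O)OC | intermediate
40 | chromium alkoxide of the ring-closed hydroxy ester (C6–C7 bond formed, methyl 2-propenoate unit on C7, configuration as in 41) | COC(=O)C(=C)[C@@H]1[C@H](O[Cr](Cl)Cl)/C=C(/C)[C@@H](OC(C)=O)C/C=C(/C)[C@@H](O[Si](C)(C)C(C)(C)C)[C@H]1OCc2ccc(OC)cc2 | intermediate
41 | (3S,6R,7R,8S,9R)-3-acetoxy-9-[(tert-butyldimethylsilyl)oxy]-8-[(4-methoxybenzyl)oxy]germacra-1(10)Z,4Z,11(13)-trien-12,6-olide | C=C1C(=O)O[C@@H]2/C=C(/C)[C@@H](OC(C)=O)C/C=C(/C)[C@@H](O[Si](C)(C)C(C)(C)C)[C@@H](OCc3ccc(OC)cc3)[C@H]12 | intermediate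
42 | (3S,6R,7S,8S,9R)-3-acetoxy-9-[(tert-butyldimethylsilyl)oxy]-8-hydroxygermacra-1(10)Z,4Z,11(13)-trien-12,6-olide | C=C1C(=O)O[C@@H]2/C=C(/C)[C@@H](OC(C)=O)C/C=C(/C)[C@@H](O[Si](C)(C)C(C)(C)C)[C@@H](O)[C@H]12 | intermediate
43 | mixed anhydride of 28 with 2,4,6-trichlorobenzoic acid | O=C(OC(=O)[C@]1(C)O[C@@H]1C)c1c(Cl)cc(Cl)cc1Cl | intermediate
44 | (3S,6R,7R,8S,9R)-3-acetoxy-9-[(tert-butyldimethylsilyl)oxy]-8-{[(2R,3R)-2,3-dimethyloxirane-2-carbonyl]oxy}germacra-1(10)Z,4Z,11(13)-trien-12,6-olide | C=C1C(=O)O[C@@H]2/C=C(/C)[C@@H](OC(C)=O)C/C=C(/C)[C@@H](O[Si](C)(C)C(C)(C)C)[C@@H](OC(=O)[C@]3(C)O[C@@H]3C)[C@H]12 | intermediate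
45 | (3S,6R,7R,8S,9R)-3-acetoxy-9-hydroxy-8-{[(2R,3R)-2,3-dimethyloxirane-2-carbonyl]oxy}germacra-1(10)Z,4Z,11(13)-trien-12,6-olide | C=C1C(=O)O[C@@H]2/C=C(/C)[C@@H](OC(C)=O)C/C=C(/C)[C@@H](O)[C@@H](OC(=O)[C@]3(C)O[C@@H]3C)[C@H]12 | target

Total step count: 27. Longest linear sequence: 18 steps (steps 3–9, then 17–27).

Steps most likely to fail

Step 24 (key step). The ring closure may lose to intermolecular coupling or to protonation of the allylchromium species at the dilution needed, and loss of the chromium–ether chelate in donor solvent would erode the face selectivity at C7. The fallback replaces the in situ organochromium reagent by an isolable allylboronate. It sets out from 35, which would be acetylated (Ac2O, pyridine) to the allylic acetate F1. A Hosomi–Miyaura borylation with allylic transposition (bis(pinacolato)diboron, CuCl, LiCl, KOAc, DMF) would then give the 2-(methoxycarbonyl)allylboronate F2 with C8 cis to CH2B. Methanolysis of the primary silyl ether (pyridinium p-toluenesulfonate, MeOH) would give the alcohol F3, and Dess–Martin oxidation the aldehyde F4. F4 would be cyclised by thermal intramolecular allylboration through a closed chair transition state (toluene, 80 °C, high dilution, Sc(OTf)3 as optional catalyst); lactonisation on work-up brings the route back to 41.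

Step 17. Facial selectivity in the addition to the α-alkoxy aldehyde may be poor (Felkin–Anh and chelate pathways competing), giving both C9 epimers. The fallback sets the stereocenter by ketone reduction instead of addition. It sets out from 30 as the epimer mixture, which would be oxidised (Dess–Martin periodinane, NaHCO3) to the enone F5. Reduction under chelation control by the α-PMB ether (Zn(BH4)2, Et2O, −30 °C) should deliver hydride to the open face of the chelate and return the 8,9-anti alcohol 30.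

Step 20. The amine-catalysed reaction may be slow enough for epimerisation of the α-alkoxy aldehyde at C8 or β-elimination of the C9 silyloxy group to compete. The fallback builds the same adduct by aldol addition and selenoxide elimination. It sets out from 33, which would be treated at −78 °C with the lithium enolate of methyl 3-(phenylselanyl)propanoate (LiN(iPr)2, THF) to give the selenide aldol adduct F6. Oxidation (H2O2, pyridine, CH2Cl2, 0 °C) and syn-elimination of the selenoxide would return 35.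

Further compounds
F1 | step 24 | methyl (4S,5R,6Z,9S,10Z)-3,9-diacetoxy-5,12-bis[(tert-butyldimethylsilyl)oxy]-4-[(4-methoxybenzyl)oxy]-6,10-dimethyl-2-methylidenedodeca-6,10-dienoate (both C3 epimers) | CC(C)(C)[Si](C)(C)OC/C=C(/C)[C@@H](OC(C)=O)C/C=C(/C)[C@@H](O[Si](C)(C)C(C)(C)C)[C@@H](OCc1ccc(OC)cc1)C(OC(C)=O)C(=C)C(=O)OC
F2 | step 24 | methyl (4S,5R,6Z,9S,10Z)-9-acetoxy-5,12-bis[(tert-butyldimethylsilyl)oxy]-4-[(4-methoxybenzyl)oxy]-6,10-dimethyl-2-[(4,4,5,5-tetramethyl-1,3,2-dioxaborolan-2-yl)methyl]dodeca-2,6,10-trienoate (C4 cis to CH2B across C2=C3) | CC(C)(C)[Si](C)(C)OC/C=C(/C)[C@@H](OC(C)=O)C/C=C(/C)[C@@H](O[Si](C)(C)C(C)(C)C)[C@@H](OCc1ccc(OC)cc1)/C=C(\CB1OC(C)(C)C(C)(C)O1)C(=O)OC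
F3 | step 24 | 12-hydroxy analogue of F2 (primary silyl ether removed) | OC/C=C(/C)[C@@H](OC(C)=O)C/C=C(/C)[C@@H](O[Si](C)(C)C(C)(C)C)[C@@H](OCc1ccc(OC)cc1)/C=C(\CB1OC(C)(C)C(C)(C)O1)C(=O)OC
F4 | step 24 | 12-oxo analogue of F2 (Z enal) | O=C/C=C(/C)[C@@H](OC(C)=O)C/C=C(/C)[C@@H](O[Si](C)(C)C(C)(C)C)[C@@H](OCc1ccc(OC)cc1)/C=C(\CB1OC(C)(C)C(C)(C)O1)C(=O)OC
F5 | step 17 | (2Z,4S,6Z,9S)-1-[(tert-butyldimethylsilyl)oxy]-9-[(4R)-2,2-dimethyl-1,3-dioxolan-4-yl]-9-[(4-methoxybenzyl)oxy]-3,7-dimethyl-8-oxonona-2,6-dien-4-yl acetate | CC(C)(C)[Si](C)(C)OC/C=C(/C)[C@@H](OC(C)=O)C/C=C(/C)C(=O)[C@@H](OCc1ccc(OC)cc1)[C@H]1COC(C)(C)O1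
F6 | step 20 | methyl (4S,5R,6Z,9S,10Z)-9-acetoxy-5,12-bis[(tert-butyldimethylsilyl)oxy]-3-hydroxy-4-[(4-methoxybenzyl)oxy]-6,10-dimethyl-2-[(phenylselanyl)methyl]dodeca-6,10-dienoate (mixture at C2 and C3) | CC(C)(C)[Si](C)(C)OC/C=C(/C)[C@@H](OC(C)=O)C/C=C(/C)[C@@H](O[Si](C)(C)C(C)(C)C)[C@@H](OCc1ccc(OC)cc1)C(O)C(C[Se]c1ccccc1)C(=O)OC
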